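The decision is whether 0.800 equiv of partner at 0.58 M substrate is worth the material, and that depends on where the flask stops.

| flask | substrate | partner | remark | time |
|---|---|---|---|---|
| Sunday's | 0.29 M | 0.80 equiv (fed, over 4.0 min) | run made earlier |  |
| Friday's | 0.43 M | 0.80 equiv (fed, over 4.0 min) | run made earlier |  |
| Tuesday's | 0.58 M | 1.2 equiv (fed, over 4.0 min) | run made earlier |  |
| flask | 0.58 M | 0.800 equiv (fed, over 4.0 min) |  | 3.0 h |

- Sunday's (time / min: isomer of the product A / %, target / %): 8.00: 66.7, 0.7; 12.0: 70.6, 0; 20.0: 73.6, 0.2; 30.0: 74.0, 0.5; 50.0: 73.3, 0.5; 80.0: 73.9, 0; 120: 73.5, 0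
- Friday's (time / min: isomer of the product A / %, target / %): 8.00: 70.0, 1.6; 12.0: 73.5, 0.3; 20.0: 75.0, 0; 30.0: 74.7, 0.5; 50.0: 75.0, 0.3; 80.0: 75.6, 0.4; 120: 75.6, 0
- Tuesday's (time / min: isomer of the product A / %, target / %): 10.0: 93.2, 0.9; 25.0: 95.1, 0; 50.0: 95.5, 0; 80.0: 95.1, 0.4; 120: 95.1, 0.1

(each reading ± 0.5 percentage points)

- the analysis behind the earlier runs scatters by 0.5 percentage points, standard deviation
- reactions considered so far: partner <-> dormant form; target <-> isomer of the product B; substrate + partner <-> target; substrate + partner <-> isomer of the product A
- the reaction counts as stopped when no species that holds the substrate changes by six tenths of a point or more over the second half of the time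

- which holds at 3.0 h: what has brought the reaction to rest, or that it has not come to rest (it is still moving / forward and back rates have come level / the partner has run out first / all of the substrate has reacted)
- amount of isomer of the product A at 3.0 h, in percent of the substrate charged

The readings from 30.0 min to 120 min in Sunday's run stay flat within the scatter of 0.5 percentage points, and their mean, 73.7%, replaces the curve. Friday's mean is 75.2% and Tuesday's, from 25.0 min on, is 95.2%.

Sunday's and Friday's runs stop below the 0.80 equiv the partner allows, and Friday's more concentrated flask stands higher. Tuesday's run, with 1.2 equiv of partner, stops short of the whole charge. Substrate and partner appear to stand side by side while nothing moves, so forward and back rates appear level, which is chemical equilibrium.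

Such a rest has a measure. The rest quotient, c(isomer of the product A) / (c(substrate) × c(partner)), is an apparent equilibrium constant. Here c(partner) is what the isomer has not consumed, dormant form included. Late target readings lie at about the scatter, so target is not counted, and isomer of the product B is not read.

The means give 153 M⁻¹ for Sunday, 148 M⁻¹ for Friday and 138 M⁻¹ for Tuesday, with a mean of 146 M⁻¹.

Set equal to that mean, the quotient puts the new flask at 76.2%. Replacing three quotients by their mean costs little: Tuesday's value gives 76.0% and Sunday's 76.4%.

The forecast says forward and back rates have come level and 76.3%, against the 76.2% reckoned here, on the ground that what remains “points to equilibrium rather than exhaustion”.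

The flask gives forward and back rates have come level and 76.2%.

    partner ⇌ dormant form (K = 0.440, k = 0.00310 s⁻¹)
    target ⇌ isomer of the product B (K = 0.950, k = 0.0260 s⁻¹)
    substrate + partner ⇌ target (K = 1.00 M⁻¹, k = 0.160 M⁻¹ s⁻¹)
    substrate + partner ⇌ isomer of the product A (K = 250 M⁻¹, k = 0.0740 M⁻¹ s⁻¹)

By the step to isomer of the product A alone, forward rate only and with the whole charges taken as there at once, substrate in the flask has a half-life of 0.34 min, far shorter than the 3.0 h asked. From 1.50 h to 3.00 h the flask holds 76.2% of isomer of the product A, with substrate at 23.3%, partner at 2.82% of its own charge and dormant form at 0.00576 M. The flask's amount of that isomer gives a rest quotient of 143 M⁻¹. With 0.320 equiv of partner, the quotient 146 M⁻¹ puts the isomer at 31.5%, and that neighbouring flask holds 31.3%.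

The runs are calculated on assumed constants.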